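**Retrosynthetic overview**

1. DMGF (7,7''-di-O-methylagathisflavone) is reached by one BCl3 unmasking of O5, O4', O5'' and O4''' of a fully alkylated 6,8''-biflavone. Ring C of unit 2 comes from cyclodehydration of a 1,3-diketone, made by C-aroylation of an o-hydroxyacetophenone whose acetyl group is placed on C4a'' by a Fries shift.
2. The strategy rests on ring A of unit 2 (C4a''-C5''-C6''-C7''-C8''-C8a''). C8'' carries the bond to C6 of unit 1 and lies between C8a''-O1'' and C7''-OMe, with C5''-O meta: a 2-arylphloroglucinol with three different oxygens.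
3. Key disconnection: this ring is assembled from 3-ethoxycyclobutenone (supplies C8a'', C6'', C5'', C4a'') and a flavon-6-yl methyl ynol ether (supplies C8'', C7''). The bonds C8a''-C8'', C7''-C6'' and C4a''-C8a'' form around the preformed C6-C8'' bond, and the ring arrives with O1'' as free OH, O7'' as OMe and O5'' as a peri ethyl ether.
4. The ynol ether comes from Negishi coupling of methoxyethynylzinc chloride (from trichloroethylene) with a 6-iodoflavone made from apigenin (7-O-methylation, 4'-O-isopropylation, C6 iodination, 5-O-methylation). The cyclobutenone comes from ketene and ethoxyacetylene.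
5. Ring order: the three rings of unit 1 come with apigenin; ring A of unit 2 forms in step 8, ring C of unit 2 in step 12; ring B of unit 2 comes with 4-(benzyloxy)benzoyl chloride.

Key step: step 8

Remark on the chemistry: the target structure defines no configuration at the C6-C8'' axis, so the racemic atropisomer mixture is the goal. Locants of unit 1 are unprimed (its B ring single-primed); those of unit 2 are double-primed (its B ring triple-primed).

**Route**

Step 1
Reactants: 1 apigenin
Product: 2 genkwanin (5-hydroxy-2-(4-hydroxyphenyl)-7-methoxy-4H-chromen-4-one)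
Conditions: MeI (1.05 equiv), K2CO3 (1.0 equiv), DMF, rt; chromatography
Reagents that add atoms: iodomethane, CI
Why: Williamson etherification under limiting base should alkylate first the 7-OH, the most acidic phenol (para to the C4 carbonyl), while the chelated 5-OH reacts last and some 7,4'-dimethyl ether is separated.

Step 2
Reactants: 2 genkwanin
Product: 3 5-hydroxy-7-methoxy-2-[4-(propan-2-yloxy)phenyl]-4H-chromen-4-one
Conditions: 2-bromopropane (3 equiv), K2CO3, DMF, 60 °C
Reagents that add atoms: 2-bromopropane, CC(C)Br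
Why: Williamson etherification of the only phenol not hydrogen-bonded to C4=O; the isopropyl ether is chosen because it should tolerate BF3 in step 10 and still fall to BCl3 in step 13.

Step 3
Reactants: 3 5-hydroxy-7-methoxy-2-[4-(propan-2-yloxy)phenyl]-4H-chromen-4-one
Product: 4 5-hydroxy-6-iodo-7-methoxy-2-[4-(propan-2-yloxy)phenyl]-4H-chromen-4-one
Conditions: BnNMe3 ICl2 (1.1 equiv), CaCO3, CH2Cl2-MeOH, rt
Reagents that add atoms: benzyltrimethylammonium dichloroiodate, C[N+](C)(C)Cc1ccccc1.Cl[I-]Cl
Why: Electrophilic aromatic iodination of 5-hydroxy-7-alkoxyflavones with this reagent goes ortho to the chelated 5-OH, at C6 and not C8, and ring A is far more electron-rich than the B ring.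

Step 4
Reactants: 4 5-hydroxy-6-iodo-7-methoxy-2-[4-(propan-2-yloxy)phenyl]-4H-chromen-4-one
Product: 5 6-iodo-5,7-dimethoxy-2-[4-(propan-2-yloxy)phenyl]-4H-chromen-4-one
Conditions: Me2SO4 (excess), K2CO3, acetone, reflux
Reagents that add atoms: dimethyl sulfate, COS(=O)(=O)OC
Why: Forcing Williamson methylation overcomes the chelation and the flanking iodine; the small peri methyl ether masks the phenol toward the zinc reagent and the ketene and is cleaved by BCl3 at the end.

Step 5
Reactants: 6 trichloroethylene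
Product: 8 (E)-1,2-dichloro-1-methoxyethene, via dichloroacetylene 7 (not isolated)
Conditions: KOMe (1.1 equiv), cat. MeOH, THF, 0 °C to rt; distillation
Reagents that add atoms: potassium methoxide, C[O-].[K+]
Why: Methoxide eliminates HCl to give dichloroacetylene in solution, to which methanol adds anti under alkoxide catalysis (first stage of the Greene ynol ether synthesis); the alkene geometry is of no consequence for step 6.

Step 6
Reactants: 8 (E)-1,2-dichloro-1-methoxyethene; 5 6-iodo-5,7-dimethoxy-2-[4-(propan-2-yloxy)phenyl]-4H-chromen-4-one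
Product: 11 5,7-dimethoxy-6-(methoxyethynyl)-2-[4-(propan-2-yloxy)phenyl]-4H-chromen-4-one, via lithium methoxyacetylide 9 (not isolated), via methoxyethynylzinc chloride 10 (not isolated)
Conditions: 8 (3 equiv), n-BuLi (2.05 equiv per 8), THF, -78 to -40 °C; ZnCl2, -78 to 0 °C; then 5, Pd(PPh3)4 (5 mol%), THF, rt to 50 °C; NaHCO3 work-up, Et3N-deactivated silica
Reagents that add atoms: none
Why: Elimination and chlorine-lithium exchange give the lithium alkoxyacetylide, and after transmetalation the Negishi coupling of alkoxyethynylzinc chlorides with aryl iodides is known; the small linear nucleophile should pass the two ortho methoxy groups, and a methyl ynol ether has no beta-hydrogen for retro-ene loss.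

Step 7
Reactants: 12 ethoxyacetylene; 13 acetone
Product: 15 3-ethoxycyclobut-2-en-1-one, via ketene 14 (not isolated)
Conditions: ketene (from pyrolysis of 13, hot-filament generator) passed into 12, CH2Cl2, -20 °C to rt; distillation
Reagents that add atoms: none
Why: (2+2) cycloaddition of ketene with the electron-rich alkyne, in which the nucleophilic CH carbon attacks the ketene carbonyl carbon and so places the ethoxy group at C3 of the cyclobutenone.

Step 8
Reactants: 11 5,7-dimethoxy-6-(methoxyethynyl)-2-[4-(propan-2-yloxy)phenyl]-4H-chromen-4-one; 15 3-ethoxycyclobut-2-en-1-one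
Product: 20 6-(4-ethoxy-2-hydroxy-6-methoxyphenyl)-5,7-dimethoxy-2-[4-(propan-2-yloxy)phenyl]-4H-chromen-4-one (racemic axis), via 3-ethoxyvinylketene 16 (not isolated), via vinylcyclobutenone 17 (not isolated), via dienylketene 18 (not isolated), via cyclohexadienone 19 (not isolated)
Conditions: 15 (2 equiv, in portions), toluene, 80 to 110 °C, sealed tube; crude stirred with K2CO3, MeOH, rt (returns any phenol acylated by excess ketene)
Reagents that add atoms: none
Why: Proposed new method: thermal four-electron electrocyclic opening of 15 gives vinylketene 16, whose carbonyl carbon is attacked by the aryl-bearing, oxygen-remote carbon of ynol ether 11 in a (2+2) cycloaddition to 17; 17 opens to dienylketene 18, which closes to 19 and tautomerises to phenol 20. The closest known reaction is the Danheiser benzannulation of 3-alkyl- and 3-arylcyclobutenones with alkyl-substituted alkoxy- and siloxyalkynes, extended here to a 3-alkoxycyclobutenone and an aryl ynol ether. The one new ring, carbocyclic ring A of unit 2, is closed by six-electron electrocyclisation (C4a''-C8a'') after the cycloaddition has made C8a''-C8'' and C7''-C6'', so the hindered C6-C8'' bond never has to be made by coupling. No stereocentre is created, and the new tetra-ortho-substituted axis forms as the racemate that the target requires. The step needs one regiochemistry, aryl between the new hydroxyl and the methoxy group, and the polarisation of the ynol ether secures it, because its carbon remote from oxygen is the nucleophile toward the ketene carbonyl. The neutral thermal conditions should leave the flavone, the aryl ethers and the methyl ynol ether intact.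

Step 9
Reactants: 20 6-(4-ethoxy-2-hydroxy-6-methoxyphenyl)-5,7-dimethoxy-2-[4-(propan-2-yloxy)phenyl]-4H-chromen-4-one
Product: 21 2-{5,7-dimethoxy-4-oxo-2-[4-(propan-2-yloxy)phenyl]-4H-chromen-6-yl}-5-ethoxy-3-methoxyphenyl acetate
Conditions: Ac2O, pyridine, DMAP (cat.), CH2Cl2, rt
Reagents that add atoms: acetic anhydride, CC(=O)OC(C)=O
Why: DMAP-catalysed O-acylation of the only free hydroxyl, which should proceed despite the flanking aryl group.

Step 10
Reactants: 21 2-{5,7-dimethoxy-4-oxo-2-[4-(propan-2-yloxy)phenyl]-4H-chromen-6-yl}-5-ethoxy-3-methoxyphenyl acetate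
Product: 23 6-(3-acetyl-4-ethoxy-2-hydroxy-6-methoxyphenyl)-5,7-dimethoxy-2-[4-(propan-2-yloxy)phenyl]-4H-chromen-4-one, via difluoroboron chelate 22 (not isolated)
Conditions: BF3·OEt2 (5 equiv), ClCH2CH2Cl, 80 °C; then MeOH-H2O, 50 °C
Reagents that add atoms: none
Why: Fries rearrangement of a 3,5-dialkoxyphenyl acetate, in which the acetyl group should settle at the one free ortho carbon (C4a'') because the product is held as the difluoroboron chelate, while BF3 lacks a nucleophilic halide and should leave the methyl, ethyl and isopropyl ethers alone.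

Step 11
Reactants: 23 6-(3-acetyl-4-ethoxy-2-hydroxy-6-methoxyphenyl)-5,7-dimethoxy-2-[4-(propan-2-yloxy)phenyl]-4H-chromen-4-one; 24 4-(benzyloxy)benzoyl chloride
Product: 25 6-(3-{3-[4-(benzyloxy)phenyl]-3-oxopropanoyl}-4-ethoxy-2-hydroxy-6-methoxyphenyl)-5,7-dimethoxy-2-[4-(propan-2-yloxy)phenyl]-4H-chromen-4-one
Conditions: LiN(SiMe3)2 (3.3 equiv), THF, -78 to -10 °C; then 24 (1.05 equiv), -78 °C to rt; aq. HCl
Reagents that add atoms: none
Why: Claisen-type C-aroylation of the lithium phenoxide-enolate, the direct variant of the Baker-Venkataraman synthesis, gives the 1,3-diketone in one operation with a non-nucleophilic base that should not touch the flavone of unit 1.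

Step 12
Reactants: 25 6-(3-{3-[4-(benzyloxy)phenyl]-3-oxopropanoyl}-4-ethoxy-2-hydroxy-6-methoxyphenyl)-5,7-dimethoxy-2-[4-(propan-2-yloxy)phenyl]-4H-chromen-4-one
Product: 26 2-[4-(benzyloxy)phenyl]-8-{5,7-dimethoxy-4-oxo-2-[4-(propan-2-yloxy)phenyl]-4H-chromen-6-yl}-5-ethoxy-7-methoxy-4H-chromen-4-one
Conditions: TsOH·H2O (0.2 equiv), toluene, 100 °C
Reagents that add atoms: none
Why: Acid-catalysed cyclodehydration of the o-hydroxyaryl 1,3-diketone (hemiketal formation, then loss of water) closes ring C of unit 2 through O1''-C2'' under conditions mild enough for the benzyl and isopropyl ethers.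

Step 13
Reactants: 26 2-[4-(benzyloxy)phenyl]-8-{5,7-dimethoxy-4-oxo-2-[4-(propan-2-yloxy)phenyl]-4H-chromen-6-yl}-5-ethoxy-7-methoxy-4H-chromen-4-one
Product: 27 DMGF (5-hydroxy-6-[5-hydroxy-2-(4-hydroxyphenyl)-7-methoxy-4-oxo-4H-chromen-8-yl]-2-(4-hydroxyphenyl)-7-methoxy-4H-chromen-4-one)
Conditions: BCl3 (1 M in CH2Cl2, 12 equiv), C6HMe5 (6 equiv), CH2Cl2, -78 °C to rt; MeOH, then aq. HCl
Reagents that add atoms: none
Why: Lewis-acid ether cleavage in which the benzyl group leaves as a cation caught by pentamethylbenzene, the isopropyl ether is cleaved by BCl3, and the peri methyl and ethyl ethers are dealkylated by chloride within the boron chelates spanning C4=O/O5 and C4''=O/O5'', while the unchelated 7- and 7''-methoxy groups should survive.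

**Compound list**

1 | apigenin | O=c1cc(-c2ccc(O)cc2)oc2cc(O)cc(O)c12 | starting material
2 | genkwanin | COc1cc(O)c2c(=O)cc(-c3ccc(O)cc3)oc2c1 | intermediate
3 | 5-hydroxy-7-methoxy-2-[4-(propan-2-yloxy)phenyl]-4H-chromen-4-one | COc1cc(O)c2c(=O)cc(-c3ccc(OC(C)C)cc3)oc2c1 | intermediate
4 | 5-hydroxy-6-iodo-7-methoxy-2-[4-(propan-2-yloxy)phenyl]-4H-chromen-4-one | COc1cc2oc(-c3ccc(OC(C)C)cc3)cc(=O)c2c(O)c1I | intermediate
5 | 6-iodo-5,7-dimethoxy-2-[4-(propan-2-yloxy)phenyl]-4H-chromen-4-one | COc1cc2oc(-c3ccc(OC(C)C)cc3)cc(=O)c2c(OC)c1I | intermediate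
6 | trichloroethylene | ClC=C(Cl)Cl | starting material
7 | dichloroacetylene (not isolated) | ClC#CCl | intermediate
8 | (E)-1,2-dichloro-1-methoxyethene | CO/C(Cl)=C\Cl | intermediate
9 | lithium methoxyacetylide (not isolated) | [Li]C#COC | intermediate
10 | methoxyethynylzinc chloride (not isolated) | COC#C[Zn]Cl | intermediate
11 | 5,7-dimethoxy-6-(methoxyethynyl)-2-[4-(propan-2-yloxy)phenyl]-4H-chromen-4-one | COC#Cc1c(OC)cc2oc(-c3ccc(OC(C)C)cc3)cc(=O)c2c1OC | intermediate
12 | ethoxyacetylene | CCOC#C | starting material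
13 | acetone | CC(C)=O | starting material
14 | ketene (not isolated) | C=C=O | intermediate
15 | 3-ethoxycyclobut-2-en-1-one | CCOC1=CC(=O)C1 | intermediate
16 | 3-ethoxybuta-1,3-dien-1-one, the vinylketene (not isolated) | CCOC(=C)C=C=O | intermediate
17 | 2-aryl-4-(1-ethoxyvinyl)-3-methoxycyclobut-2-en-1-one, aryl = flavon-6-yl of 11 (not isolated) | CCOC(=C)C1C(OC)=C(c2c(OC)cc3oc(-c4ccc(OC(C)C)cc4)cc(=O)c3c2OC)C1=O | intermediate
18 | (3E)-2-aryl-5-ethoxy-3-methoxyhexa-1,3,5-trien-1-one, the dienylketene (not isolated) | CCOC(=C)/C=C(/OC)C(=C=O)c1c(OC)cc2oc(-c3ccc(OC(C)C)cc3)cc(=O)c2c1OC | intermediate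
19 | 2-aryl-5-ethoxy-3-methoxycyclohexa-2,4-dien-1-one (not isolated) | CCOC1=CC(OC)=C(c2c(OC)cc3oc(-c4ccc(OC(C)C)cc4)cc(=O)c3c2OC)C(=O)C1 | intermediate
20 | 6-(4-ethoxy-2-hydroxy-6-methoxyphenyl)-5,7-dimethoxy-2-[4-(propan-2-yloxy)phenyl]-4H-chromen-4-one (racemic axis) | CCOc1cc(O)c(-c2c(OC)cc3oc(-c4ccc(OC(C)C)cc4)cc(=O)c3c2OC)c(OC)c1 | intermediate
21 | 2-{5,7-dimethoxy-4-oxo-2-[4-(propan-2-yloxy)phenyl]-4H-chromen-6-yl}-5-ethoxy-3-methoxyphenyl acetate | CCOc1cc(OC(C)=O)c(-c2c(OC)cc3oc(-c4ccc(OC(C)C)cc4)cc(=O)c3c2OC)c(OC)c1 | intermediate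
22 | difluoroboron chelate of 23 (not isolated) | CCOc1cc(OC)c(-c2c(OC)cc3oc(-c4ccc(OC(C)C)cc4)cc(=O)c3c2OC)c2O[B-](F)(F)[O+]=C(C)c12 | intermediate
23 | 6-(3-acetyl-4-ethoxy-2-hydroxy-6-methoxyphenyl)-5,7-dimethoxy-2-[4-(propan-2-yloxy)phenyl]-4H-chromen-4-one | CCOc1cc(OC)c(-c2c(OC)cc3oc(-c4ccc(OC(C)C)cc4)cc(=O)c3c2OC)c(O)c1C(C)=O | intermediate
24 | 4-(benzyloxy)benzoyl chloride | O=C(Cl)c1ccc(OCc2ccccc2)cc1 | starting material
25 | 6-(3-{3-[4-(benzyloxy)phenyl]-3-oxopropanoyl}-4-ethoxy-2-hydroxy-6-methoxyphenyl)-5,7-dimethoxy-2-[4-(propan-2-yloxy)phenyl]-4H-chromen-4-one | CCOc1cc(OC)c(-c2c(OC)cc3oc(-c4ccc(OC(C)C)cc4)cc(=O)c3c2OC)c(O)c1C(=O)CC(=O)c1ccc(OCc2ccccc2)cc1 | intermediate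
26 | 2-[4-(benzyloxy)phenyl]-8-{5,7-dimethoxy-4-oxo-2-[4-(propan-2-yloxy)phenyl]-4H-chromen-6-yl}-5-ethoxy-7-methoxy-4H-chromen-4-one | CCOc1cc(OC)c(-c2c(OC)cc3oc(-c4ccc(OC(C)C)cc4)cc(=O)c3c2OC)c2oc(-c3ccc(OCc4ccccc4)cc3)cc(=O)c12 | intermediate
27 | DMGF (7,7''-di-O-methylagathisflavone, racemic axis) | COc1cc2oc(-c3ccc(O)cc3)cc(=O)c2c(O)c1-c1c(OC)cc(O)c2c(=O)cc(-c3ccc(O)cc3)oc12 | target

**Step count and risks**

Total step count: 13. Longest linear sequence: 11 steps (steps 1, 2, 3, 4, 6, 8, 9, 10, 11, 12, 13 from apigenin; steps 5 and 7 are side branches).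

Steps most likely to fail:

1. Step 8 (proposed new method). The push-pull stabilised 3-ethoxycyclobutenone may open only slowly. The vinylketene may then be lost to self-condensation or to acylation of the product phenol faster than it adds to the hindered, aryl-conjugated ynol ether. Fallback: the C6-C8'' bond is made by cross-coupling, setting out from 5 and rejoining the route at 23. Iodide 5 is borylated (B2pin2, PdCl2(dppf), KOAc, dioxane, 90 °C) to 5,7-dimethoxy-2-[4-(propan-2-yloxy)phenyl]-6-(4,4,5,5-tetramethyl-1,3,2-dioxaborolan-2-yl)-4H-chromen-4-one F1. Purchased 1-(2,6-dihydroxy-4-methoxyphenyl)ethan-1-one is mono-ethylated (EtI, K2CO3, acetone; the second hydroxyl is held by chelation) to 1-(2-ethoxy-6-hydroxy-4-methoxyphenyl)ethan-1-one F2. F2 is iodinated ortho to the chelated hydroxyl (BnNMe3 ICl2, CaCO3, CH2Cl2-MeOH) to 1-(6-ethoxy-2-hydroxy-3-iodo-4-methoxyphenyl)ethan-1-one F3. Suzuki-Miyaura coupling of F1 with F3 (Pd(OAc)2, SPhos, K3PO4, toluene-water, 100 °C) should then give acetophenone 23 directly, bypassing 20 to 22.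

2. Step 6. Oxidative addition at the electron-rich iodide flanked by two methoxy groups may be slow. The zinc acetylide may decompose on warming, and the ynol ether may hydrate during isolation. Fallback: a Stille coupling with an isolated tin reagent, setting out from 8 and 5 and rejoining at 11. Acetylide 9, made from 8 as in step 6, is quenched with Bu3SnCl to give tributyl(methoxyethynyl)stannane F4, which is distilled. F4 is coupled with 5 under neutral, salt-free conditions (Pd(PPh3)4, CuI, toluene, 80 °C) to give 11.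

3. Step 10. The acetyl group may migrate to the para carbon (C6'', between the ethoxy and methoxy groups), may be lost to return 20, or the Lewis acid may attack an ether. Fallback: regiospecific ortho-formylation, setting out from 20 and rejoining at 23. Phenol 20 is formylated through its magnesium phenoxide (MgCl2, Et3N, paraformaldehyde, MeCN, reflux; Casnati-Skattebøl reaction, ortho only) to 3-{5,7-dimethoxy-4-oxo-2-[4-(propan-2-yloxy)phenyl]-4H-chromen-6-yl}-6-ethoxy-2-hydroxy-4-methoxybenzaldehyde F5. MeMgBr (3 equiv, THF, -78 to 0 °C) adds to the aldehyde to give 6-[4-ethoxy-2-hydroxy-3-(1-hydroxyethyl)-6-methoxyphenyl]-5,7-dimethoxy-2-[4-(propan-2-yloxy)phenyl]-4H-chromen-4-one F6. Oxidation of the benzylic alcohol with MnO2 (CH2Cl2, rt) should give 23.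

Further compounds
F1 | step 8 | 5,7-dimethoxy-2-[4-(propan-2-yloxy)phenyl]-6-(4,4,5,5-tetramethyl-1,3,2-dioxaborolan-2-yl)-4H-chromen-4-one | COc1cc2oc(-c3ccc(OC(C)C)cc3)cc(=O)c2c(OC)c1B1OC(C)(C)C(C)(C)O1
F2 | step 8 | 1-(2-ethoxy-6-hydroxy-4-methoxyphenyl)ethan-1-one | CCOc1cc(OC)cc(O)c1C(C)=O
F3 | step 8 | 1-(6-ethoxy-2-hydroxy-3-iodo-4-methoxyphenyl)ethan-1-one | CCOc1cc(OC)c(I)c(O)c1C(C)=O
F4 | step 6 | tributyl(methoxyethynyl)stannane | CCCC[Sn](CCCC)(CCCC)C#COC
F5 | step 10 | 3-{5,7-dimethoxy-4-oxo-2-[4-(propan-2-yloxy)phenyl]-4H-chromen-6-yl}-6-ethoxy-2-hydroxy-4-methoxybenzaldehyde | CCOc1cc(OC)c(-c2c(OC)cc3oc(-c4ccc(OC(C)C)cc4)cc(=O)c3c2OC)c(O)c1C=O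
F6 | step 10 | 6-[4-ethoxy-2-hydroxy-3-(1-hydroxyethyl)-6-methoxyphenyl]-5,7-dimethoxy-2-[4-(propan-2-yloxy)phenyl]-4H-chromen-4-one | CCOc1cc(OC)c(-c2c(OC)cc3oc(-c4ccc(OC(C)C)cc4)cc(=O)c3c2OC)c(O)c1C(C)O
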